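Assumption: positions are cited in cembrane numbering (C1 carries the isopropylidene, C2 is the enone carbonyl, C3/C4 the oxirane, C8 the methyl-bearing CH, C9 the second ketone, C12 the acetoxy carbon; the target is 3R,4S,8S,12R), and (R)-(−)-linalool of high ee and isomerically pure methyl (E)-geranate are taken as purchased.

**Retrosynthetic overview**
- Oxirane last: the target comes from the 14-membered cross-conjugated dienone by catalyst-controlled nucleophilic epoxidation of the C3=C4 enone; the C1=C15 isopropylidene enone is left alone.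
- Macrocycle first: C1–C2 disconnection of the dienone to an open-chain C20 enoyl chloride whose terminal isopropylidene alkene attacks the C2 acylium (laboratory counterpart of the geranylgeranyl C1→C14 closure), with the C9 ketone, the C8 centre and the C12 tertiary acetate already in place.
- C9–C10 disconnection of the seco acid: acyl cross-coupling of the alkylborane from (R)-linalyl acetate (brings C12) with an (S)-α-methyl thioester (C2–C9).
- The thioester comes from methyl geranate by allylic oxidation of the E-methyl group and asymmetric hydrogenation (sets C8).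

**Route**

Step 1
Reactants: 1 (R)-(−)-linalool
Product: 2 (3R)-3,7-dimethylocta-1,6-dien-3-yl acetate ((R)-linalyl acetate)
Conditions: Ac2O, Et3N, DMAP (cat.), CH2Cl2, rt, 36 h
Reagents that add atoms: acetic anhydride, CC(=O)OC(C)=O
Why: DMAP-catalysed acetylation of the tertiary alcohol under basic conditions avoids the acid-promoted allylic rearrangement of linalool and does not touch the C–O bond, so the (R) centre (future C12) is retained.

Step 2
Reactants: 3 methyl (2E)-3,7-dimethylocta-2,6-dienoate (methyl geranate)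
Product: 4 methyl (2E,6E)-3,7-dimethyl-8-oxoocta-2,6-dienoate
Conditions: SeO2 (1.1 equiv), 95% EtOH, reflux
Reagents that add atoms: selenium dioxide, O=[Se]=O
Why: Riley allylic oxidation (ene reaction then [2,3]-shift) takes place at the E-methyl group of the electron-rich terminal trisubstituted alkene and gives the (E)-enal, while the ester-deactivated C2=C3 alkene does not react.

Step 3
Reactants: 4 methyl (2E,6E)-3,7-dimethyl-8-oxoocta-2,6-dienoate
Product: 5 (2E,6E)-8-methoxy-2,6-dimethyl-8-oxoocta-2,6-dienoic acid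
Conditions: NaClO2, NaH2PO4, 2-methyl-2-butene, t-BuOH/H2O, 0 °C to rt
Reagents that add atoms: sodium chlorite, [Na+].[O-]Cl=O
Why: Pinnick oxidation converts only the aldehyde into the acid, the scavenger removes HOCl so that neither alkene is attacked or isomerised.

Step 4
Reactants: 5 (2E,6E)-8-methoxy-2,6-dimethyl-8-oxoocta-2,6-dienoic acid
Product: 6 (2S,6E)-8-methoxy-2,6-dimethyl-8-oxooct-6-enoic acid
Conditions: H2 (4 atm), Ru(OAc)2[(S)-H8-BINAP] (1 mol%), MeOH, rt
Reagents that add atoms: none
Why: Noyori-type carboxylate-directed Ru–BINAP asymmetric hydrogenation of a tiglic-acid-type (E)-2-methyl-2-enoic acid sets the future C8 as (S) (the (S)-ligand is chosen by analogy with tiglic acid giving (S)-2-methylbutanoic acid), and the ester-bearing alkene, which cannot bind ruthenium as a carboxylate, is not reduced.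

Step 5
Reactants: 6 (2S,6E)-8-methoxy-2,6-dimethyl-8-oxooct-6-enoic acid
Product: 7 methyl (2E,7S)-8-(ethylsulfanyl)-3,7-dimethyl-8-oxooct-2-enoate
Conditions: EtSH, DCC, DMAP (cat.), CH2Cl2, 0 °C to rt
Reagents that add atoms: ethanethiol, CCS
Why: Steglich thioesterification activates the only free carboxyl group, and a simple α-methyl alkanoic acid keeps its configuration under these conditions.

Step 6
Reactants: 2 (R)-linalyl acetate; 7 methyl (2E,7S)-8-(ethylsulfanyl)-3,7-dimethyl-8-oxooct-2-enoate
Product: 9 methyl (2E,7S,11R)-11-acetoxy-3,7,11,15-tetramethyl-8-oxohexadeca-2,14-dienoate, via borane 8 (not isolated)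
Conditions: 2, 9-BBN, THF, 0 °C to rt; then 7, Pd2(dba)3 (2.5 mol%), P(2-furyl)3, CuTC, Cs2CO3, THF, 45 °C
Reagents that add atoms: none
Why: 9-BBN hydroborates only the monosubstituted vinyl group (anti-Markovnikov, trisubstituted alkene untouched) and the B-alkyl-9-BBN then undergoes Liebeskind–Srogl acyl cross-coupling with the thioester to give the C9 ketone, no stereocentre being formed and both existing ones (C8 from step 4, C12 from linalool) lying outside the bonds that change.

Step 7
Reactants: 9 methyl (2E,7S,11R)-11-acetoxy-3,7,11,15-tetramethyl-8-oxohexadeca-2,14-dienoate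
Product: 11 (2E,7S,11R)-11-acetoxy-3,7,11,15-tetramethyl-8-oxohexadeca-2,14-dienoic acid, via trimethylstannyl ester 10 (not isolated)
Conditions: Me3SnOH, ClCH2CH2Cl, 70 °C; then 1 M HCl wash
Reagents that add atoms: trimethyltin hydroxide, C[Sn](C)(C)O
Why: Trimethyltin hydroxide ester hydrolysis is governed by the size of the alkoxy group, so the methyl ester is cleaved while the tert-alkyl acetate survives, and its low basicity leaves the α-methyl ketone centre unepimerised.

Step 8
Reactants: 11 (2E,7S,11R)-11-acetoxy-3,7,11,15-tetramethyl-8-oxohexadeca-2,14-dienoic acid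
Product: 14 (3E,8S,12R)-12-acetoxycembra-1(15),3-diene-2,9-dione, via acid chloride 12 (not isolated), via chloro ketone 13 (not isolated)
Conditions: 1-chloro-N,N,2-trimethylprop-1-en-1-amine (Ghosez reagent), CH2Cl2, 0 °C; slow addition to SnCl4 (3 equiv), CH2Cl2 (1 mM), −78 °C; then DBU, −78 to 0 °C
Reagents that add atoms: none
Why: Kato-type acyl cation–olefin macrocyclisation (intramolecular Friedel–Crafts acylation of an alkene) in which the conjugated acylium is attacked by the only π-nucleophile left in the chain, the terminal isopropylidene alkene, at its CH carbon to close the 14-membered ring through C1–C2 (the 2E geometry rules out small rings), chloride caps the C15 cation, and DBU removes HCl by E1cB towards C1 to give the conjugated isopropylidene ketone, with C8 and C12 carried in unchanged and the transient C1 centre erased.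

Step 9
Reactants: 14 (3E,8S,12R)-12-acetoxycembra-1(15),3-diene-2,9-dione
Product: 15 (3R,4S,8S,12R)-12-acetoxy-3,4-epoxycembr-1(15)-ene-2,9-dione (CNP0229580.1)
Conditions: TBHP (decane), La(O-i-Pr)3/(S)-BINOL/Ph3As=O (15 mol% each), 4 Å MS, THF, rt
Reagents that add atoms: tert-butyl hydroperoxide, CC(C)(C)OO
Why: Weitz–Scheffer nucleophilic epoxidation in its Shibasaki lanthanum–BINOL version, in which the La-bound peroxide adds to C4 of the C3=C4 enone (planar, s-cis) rather than to the twisted tetrasubstituted C1=C15 enone, ring closure keeps the E geometry as the trans oxirane, and the (S)-BINOL complex (antipode of the one reported to give (αS,βR)-epoxy ketones from simple E-enones, sense to be confirmed on the first run) selects the (3R,4S) face independently of the remote C8 and C12 centres.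

**Compound list**
1 | (R)-(−)-linalool, (3R)-3,7-dimethylocta-1,6-dien-3-ol | C=C[C@@](O)(C)CCC=C(C)C | starting material
2 | (R)-linalyl acetate, (3R)-3,7-dimethylocta-1,6-dien-3-yl acetate | C=C[C@@](OC(C)=O)(C)CCC=C(C)C | intermediate
3 | methyl geranate, methyl (2E)-3,7-dimethylocta-2,6-dienoate | COC(=O)/C=C(\C)CCC=C(C)C | starting material
4 | methyl (2E,6E)-3,7-dimethyl-8-oxoocta-2,6-dienoate | COC(=O)/C=C(\C)CC/C=C(\C)C=O | intermediate
5 | (2E,6E)-8-methoxy-2,6-dimethyl-8-oxoocta-2,6-dienoic acid | COC(=O)/C=C(\C)CC/C=C(\C)C(=O)O | intermediate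
6 | (2S,6E)-8-methoxy-2,6-dimethyl-8-oxooct-6-enoic acid | COC(=O)/C=C(\C)CCC[C@H](C)C(=O)O | intermediate
7 | methyl (2E,7S)-8-(ethylsulfanyl)-3,7-dimethyl-8-oxooct-2-enoate | COC(=O)/C=C(\C)CCC[C@H](C)C(=O)SCC | intermediate
8 | 9-[(3S)-3-acetoxy-3,7-dimethyloct-6-en-1-yl]-9-borabicyclo[3.3.1]nonane (same spatial arrangement as 2; only the CIP label changes) | C1CCC2CCCC1B2CC[C@@](OC(C)=O)(C)CCC=C(C)C | intermediate (not isolated)
9 | methyl (2E,7S,11R)-11-acetoxy-3,7,11,15-tetramethyl-8-oxohexadeca-2,14-dienoate | COC(=O)/C=C(\C)CCC[C@H](C)C(=O)CC[C@@](OC(C)=O)(C)CCC=C(C)C | intermediate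
10 | trimethylstannyl (2E,7S,11R)-11-acetoxy-3,7,11,15-tetramethyl-8-oxohexadeca-2,14-dienoate | C[Sn](C)(C)OC(=O)/C=C(\C)CCC[C@H](C)C(=O)CC[C@@](OC(C)=O)(C)CCC=C(C)C | intermediate (not isolated)
11 | (2E,7S,11R)-11-acetoxy-3,7,11,15-tetramethyl-8-oxohexadeca-2,14-dienoic acid | OC(=O)/C=C(\C)CCC[C@H](C)C(=O)CC[C@@](OC(C)=O)(C)CCC=C(C)C | intermediate
12 | (2E,7S,11R)-11-acetoxy-3,7,11,15-tetramethyl-8-oxohexadeca-2,14-dienoyl chloride | ClC(=O)/C=C(\C)CCC[C@H](C)C(=O)CC[C@@](OC(C)=O)(C)CCC=C(C)C | intermediate (not isolated)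
13 | (3E,8S,12R)-12-acetoxy-15-chlorocembr-3-ene-2,9-dione, both C1 epimers | O=C1/C=C(\C)CCC[C@H](C)C(=O)CC[C@@](OC(C)=O)(C)CCC1C(C)(C)Cl | intermediate (not isolated)
14 | (3E,8S,12R)-12-acetoxycembra-1(15),3-diene-2,9-dione | O=C1/C=C(\C)CCC[C@H](C)C(=O)CC[C@@](OC(C)=O)(C)CCC1=C(C)C | intermediate
15 | (3R,4S,8S,12R)-12-acetoxy-3,4-epoxycembr-1(15)-ene-2,9-dione | CC(=O)O[C@@]1(C)CCC(=O)[C@@H](C)CCC[C@]2(C)O[C@H]2C(=O)C(=C(C)C)CC1 | target

**Step count and risks**
Total steps: 9. Longest linear sequence: 8 steps (3 to 15, steps 2–9).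

The step most likely to fail is step 8. SnCl4 may ionise the tertiary acetate, or the C9 ketone may intercept the acylium or the alkene, and oligomers compete with the 14-membered ring. The fallback sets out from acid 11 and comes back at dienone 14, keeping the same C1–C2 bond but making it by a carbonyl-ene closure under a milder, proton-scavenging Lewis acid. Acid 11 is converted with EtSH/DCC/DMAP into the S-ethyl thioester F1. Fukuyama reduction (Et3SiH, Pd/C, acetone) gives the enal F2. Me2AlCl in CH2Cl2 at high dilution (−78 to 0 °C) closes the ring by intramolecular ene reaction of the terminal alkene with the aldehyde to give the allylic alcohol F3, which carries an isopropenyl group at C1. Dess–Martin oxidation gives the isopropenyl ketone F4, and catalytic DBU moves the β,γ-alkene into conjugation to give 14.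

Second is step 9. A β,β-dialkyl enone flanked by a second alkene lies outside the documented scope of the lanthanum–BINOL epoxidation, so conversion or face selectivity may be poor. The fallback sets out from dienone 14 and comes back at target 15. Luche reduction (NaBH4, CeCl3·7H2O, MeOH, −40 °C) of both ketones gives the diol F5. Sharpless asymmetric epoxidation (Ti(O-i-Pr)4, L-(+)-DIPT, TBHP, 4 Å MS, CH2Cl2, −20 °C) epoxidises only the geraniol-like C3=C4 alkene of the C2 allylic alcohol, on the face that corresponds to (2S,3S)-epoxygeraniol, to give the epoxy diol F6. Only the C2 epimer matched to the tartrate reacts quickly, so the other is recycled by oxidation to 14. Buffered Dess–Martin oxidation of both carbinols then returns 15 without touching C8.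

Third is step 6. The carbonate needed to activate the alkylborane may epimerise the thioester α-centre, and the one-pot hydroboration and coupling may be low-yielding. The fallback sets out from linalyl acetate 2 (through borane 8) and comes back at keto ester 9 by a base-free organozinc coupling. Borane 8 is iodinated (I2, NaOMe, MeOH, 0 °C) to the iodide F7. Zinc insertion (Zn dust, LiCl, THF) gives the alkylzinc iodide F8. Fukuyama coupling of F8 with thioester 7 (PdCl2(PPh3)2, toluene, rt) gives 9.

**Further compounds**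
F1 | step 8 | S-ethyl (2E,7S,11R)-11-acetoxy-3,7,11,15-tetramethyl-8-oxohexadeca-2,14-dienethioate | CCSC(=O)/C=C(\C)CCC[C@H](C)C(=O)CC[C@@](OC(C)=O)(C)CCC=C(C)C
F2 | step 8 | (2E,7S,11R)-11-acetoxy-3,7,11,15-tetramethyl-8-oxohexadeca-2,14-dienal | O=C/C=C(\C)CCC[C@H](C)C(=O)CC[C@@](OC(C)=O)(C)CCC=C(C)C
F3 | step 8 | (3E,8S,12R)-12-acetoxy-2-hydroxycembra-3,15-dien-9-one, C1/C2 epimers | OC1/C=C(\C)CCC[C@H](C)C(=O)CC[C@@](OC(C)=O)(C)CCC1C(C)=C
F4 | step 8 | (3E,8S,12R)-12-acetoxycembra-3,15-diene-2,9-dione, C1 epimers | O=C1/C=C(\C)CCC[C@H](C)C(=O)CC[C@@](OC(C)=O)(C)CCC1C(C)=C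
F5 | step 9 | (3E,8S,12R)-12-acetoxycembra-1(15),3-diene-2,9-diol, C2/C9 epimers | OC1/C=C(\C)CCC[C@H](C)C(O)CC[C@@](OC(C)=O)(C)CCC1=C(C)C
F6 | step 9 | (3S,4S,8S,12R)-12-acetoxy-3,4-epoxycembr-1(15)-ene-2,9-diol, oxirane as in 15 (CIP label at C3 changes), C2/C9 carbinols unassigned | CC(=O)O[C@@]1(C)CCC(O)[C@@H](C)CCC[C@]2(C)O[C@H]2C(O)C(=C(C)C)CC1
F7 | step 6 | (3R)-1-iodo-3,7-dimethyloct-6-en-3-yl acetate | ICC[C@@](OC(C)=O)(C)CCC=C(C)C
F8 | step 6 | [(3R)-3-acetoxy-3,7-dimethyloct-6-en-1-yl]zinc iodide | I[Zn]CC[C@@](OC(C)=O)(C)CCC=C(C)C
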